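Ring A is cut at C7–C8. C8 carries the methylene bridge to ring D and lies next to C8a–O1, so it corresponds to the vinylogously acidic lateral CH2 of a 6-(2-arylethyl)-4-pyrone (ring C). In one operation this carbon is deprotonated and acylated by the ester of an (E)-β-methoxyacrylate arm on pyrone C5 (future C4a). Ring A closes and aromatises with the bridge locked at C8, the 7-OH free and the flavone C5 oxygen masked as OMe. The precursor is a 3-methoxy-2-phenyl-4-pyrone that already holds the complete, benzyl-protected ring D on its C6 ethyl chain. It is assembled by an acylketene hetero-Diels–Alder reaction, iodination, Sonogashira coupling and methanol addition.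

Key step: step 12

Remark: ArD stands for 2,4-bis(benzyloxy)-6-methoxy-5-methyl-3-(3-phenylpropanoyl)phenyl, bonded through C1. Monocyclic pyrones carry pyrone numbering (O1, 2-Ph, 3-OMe, 4-oxo) and the bicyclic compounds carry flavone numbering. The target has no stereocentre; the alkene geometry of the silyl enol ether and the stereocentres of transient intermediates are erased in the step that forms them or the next one.

Step 1
Reactants: 1 2-methylbenzene-1,3,5-triol; 2 3-phenylpropanoyl chloride
Product: 3 1-(2,4,6-trihydroxy-3-methylphenyl)-3-phenylpropan-1-one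
Conditions: AlCl3, PhNO2/CH2Cl2, 0 °C → 50 °C; aq HCl
Reagents that add atoms: none
Why: Friedel–Crafts acylation (with Fries migration of any O-acyl ester under the same conditions) of the highly nucleophilic phloroglucinol ring; the two unsubstituted carbons of 1 are equivalent and the first acyl group deactivates the ring toward a second.

Step 2
Reactants: 3 1-(2,4,6-trihydroxy-3-methylphenyl)-3-phenylpropan-1-one
Product: 4 1-(2,6-dihydroxy-4-methoxy-3-methylphenyl)-3-phenylpropan-1-one
Conditions: Me2SO4 (1.05 equiv), K2CO3 (1.1 equiv), acetone, rt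
Reagents that add atoms: dimethyl sulfate, COS(=O)(=O)OC
Why: Williamson O-methylation with limiting reagent: the hydroxyl para to the acyl group is the most acidic and is not chelated, whereas both ortho hydroxyls are held back by hydrogen bonding to the ketone, so mono-methylation should occur at O-4.

Step 3
Reactants: 4 1-(2,6-dihydroxy-4-methoxy-3-methylphenyl)-3-phenylpropan-1-one
Product: 5 2,4-dihydroxy-6-methoxy-5-methyl-3-(3-phenylpropanoyl)benzaldehyde
Conditions: POCl3, DMF, MeCN, 0 °C → rt; then H2O, 50 °C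
Reagents that add atoms: N,N-dimethylformamide, CN(C)C=O; water, O
Why: Vilsmeier–Haack formylation at the only unsubstituted ring carbon, which is activated by an ortho hydroxyl, an ortho methoxyl and a para hydroxyl, so that at low temperature ring attack should outrun the slower reaction at the ketone α-methylene; hydrolysis of the iminium salt releases the aldehyde.

Step 4
Reactants: 5 2,4-dihydroxy-6-methoxy-5-methyl-3-(3-phenylpropanoyl)benzaldehyde
Product: 6 2,4-bis(benzyloxy)-6-methoxy-5-methyl-3-(3-phenylpropanoyl)benzaldehyde (ArD–CHO)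
Conditions: BnBr (2.6 equiv), K2CO3, DMF, 60 °C
Reagents that add atoms: benzyl bromide, BrCc1ccccc1
Why: Williamson etherification: K2CO3 in warm DMF overcomes the chelation of both hydroxyls, and because every ring carbon is substituted O-benzylation is the productive pathway.

Step 5
Reactants: 6 ArD–CHO; 7 2,2-dimethyl-1,3-dioxane-4,6-dione (Meldrum's acid)
Product: 10 3-(ArD)propanoic acid, via arylidene Meldrum's acid 8 (not isolated), via benzyl Meldrum's acid 9 (not isolated)
Conditions: HCO2H/Et3N (5:2), 100 °C; aq HCl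
Reagents that add atoms: none
Why: Knoevenagel condensation with Meldrum's acid, conjugate hydride transfer from formate to the alkylidene Meldrum's acid and hydrolytic decarboxylation in one pot; these soft conditions leave the enolisable ketone and the benzyl ethers alone, which a strongly basic chain extension would not.

Step 6
Reactants: 10 3-(ArD)propanoic acid; 7 Meldrum's acid
Product: 11 5-[3-(ArD)-1-hydroxypropylidene]-2,2-dimethyl-1,3-dioxane-4,6-dione (acyl Meldrum's acid, enol form)
Conditions: DCC, DMAP, CH2Cl2, 0 °C → rt; filtration, aq KHSO4 wash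
Reagents that add atoms: none
Why: Carbodiimide/DMAP C-acylation of Meldrum's acid, the standard entry to acyl Meldrum's acids as latent acylketenes; the crude enol is used directly.

Step 7
Reactants: 12 2-methoxy-1-phenylethan-1-one
Product: 13 tert-butyl{[(Z)-2-methoxy-1-phenylethenyl]oxy}dimethylsilane
Conditions: TBSOTf, Et3N, CH2Cl2, 0 °C
Reagents that add atoms: tert-butyldimethylsilyl trifluoromethanesulfonate, CC(C)(C)[Si](C)(C)OS(=O)(=O)C(F)(F)F
Why: Soft enolisation and O-silylation (silyl enol ether formation) at the only enolisable position; the Z isomer is expected to predominate and the geometry is of no consequence.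

Step 8
Reactants: 11 acyl Meldrum's acid; 13 silyl enol ether
Product: 16 6-[2-(ArD)ethyl]-3-methoxy-2-phenyl-4H-pyran-4-one, via acylketene 14 (not isolated), via dihydropyranone cycloadduct 15 (not isolated)
Conditions: 11 added slowly to 13 (3 equiv), PhMe, 100 °C; then TsOH·H2O (cat.), 50 °C
Reagents that add atoms: none
Why: Thermolysis of the acyl Meldrum's acid releases acetone and CO2 to give acylketene 14, which undergoes the hetero-Diels–Alder reaction of acylketenes with enol ethers (ketene carbon to the methoxy-bearing carbon of 13, acyl oxygen to the phenyl- and siloxy-bearing carbon), and acid then eliminates the silanol to aromatise the 4-pyrone; a stepwise C-acylation would give a 1,3,5-triketone that cyclodehydrates to the same pyrone.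

Step 9
Reactants: 16 6-[2-(ArD)ethyl]-3-methoxy-2-phenyl-4H-pyran-4-one
Product: 17 6-[2-(ArD)ethyl]-5-iodo-3-methoxy-2-phenyl-4H-pyran-4-one
Conditions: NIS, TFA (cat.), MeCN, rt
Reagents that add atoms: N-iodosuccinimide, O=C1CCC(=O)N1I
Why: Electrophilic iodination at C5, the only C–H of the pyrone and the α-carbon of its vinylogous ester, hence its most nucleophilic site; ring D has no free position and the remaining arenes are unactivated.

Step 10
Reactants: 17 5-iodopyrone; 18 methyl prop-2-ynoate (methyl propiolate)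
Product: 19 methyl 3-{6-[2-(ArD)ethyl]-3-methoxy-4-oxo-2-phenyl-4H-pyran-5-yl}prop-2-ynoate
Conditions: Pd(PPh3)2Cl2 (5 mol%), CuI (10 mol%), K2CO3, THF, 60 °C, 18 (4 equiv) added in portions
Reagents that add atoms: none
Why: Sonogashira coupling at the electron-poor C5–I bond, run with an inorganic base because amines add to methyl propiolate and can open 4-pyrones.

Step 11
Reactants: 19 pyronyl ynoate
Product: 20 methyl (2E)-3-{6-[2-(ArD)ethyl]-3-methoxy-4-oxo-2-phenyl-4H-pyran-5-yl}-3-methoxyprop-2-enoate
Conditions: NaOMe (0.3 equiv), MeOH/THF, 0 °C → rt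
Reagents that add atoms: methanol, CO
Why: Base-catalysed oxa-Michael addition of methanol to the ynoate at the carbon β to the ester; reversible addition and loss of methoxide should equilibrate the enol ether to the usual β-alkoxyacrylate geometry (OMe trans to the ester, E), which holds the ester cis to the pyrone.

Step 12
Reactants: 20 (E)-β-methoxyacrylate pyrone
Product: 22 8-[(ArD)methyl]-7-hydroxy-3,5-dimethoxy-2-phenyl-4H-chromen-4-one, via dienone 21 (not isolated)
Conditions: LiN(SiMe3)2 (3.3 equiv), THF, −78 °C → 0 °C; AcOH quench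
Reagents that add atoms: none
Why: Proposed new method: LiN(SiMe3)2 is expected to deprotonate the CH2 attached to pyrone C6, giving a dienolate delocalised over C6=C5 onto the C4 oxygen, while further base stores the hindered ring D ketone as an inert enolate; the lateral carbon then adds to the ester carbonyl, methoxide is expelled, and deprotonation of dienone 21 gives the aromatic C7 phenoxide, which makes the sequence irreversible. The closest known reaction types are the lateral metalation–acylation of 2-alkyl-4-pyrones and chromones and the Claisen or Dieckmann aromatisation of polycarbonyl chains to resorcinols. Ring A closes in a 6-(enolendo)-exo-trig mode and the C7–C8 bond is the only skeletal bond formed; no stereocentre results, since C8 of 21 is planarised on enolisation. The step needs C- rather than O-acylation and the bridge at C8 rather than C6: attack through the dienolate oxygen would give a non-aromatic enol lactone that methoxide reopens, whereas C-acylation is drained by aromatisation, and the nucleophilic carbon already bears the ring D methylene and is bonded to the pyrone carbon next to O1, so only the 8-substituted flavone can form. The E enol ether holds the ester cis to the pyrone within reach of that carbon, its methyl ether prevents the arm from becoming a deactivating β-keto ester enolate, and liberated methoxide can return any Z isomer to the reactive geometry by addition–elimination.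

Step 13
Reactants: 22 8-[(ArD)methyl]-7-hydroxy-3,5-dimethoxy-2-phenyl-4H-chromen-4-one
Product: 23 8-{[2,4-dihydroxy-6-methoxy-5-methyl-3-(3-phenylpropanoyl)phenyl]methyl}-5,7-dihydroxy-3-methoxy-2-phenyl-4H-chromen-4-one (target)
Conditions: BCl3 (8 equiv), C6HMe5 (6 equiv), CH2Cl2, −78 °C → 0 °C; MeOH, then H2O
Reagents that add atoms: none
Why: Lewis-acid ether cleavage: BCl3 removes the benzyl ethers at low temperature, pentamethylbenzene capturing the benzyl cations so that C6 of ring A is not benzylated, and cleaves the 5-OMe through its six-membered boron chelate with the C4 carbonyl, while the 3-OMe and the unchelated ring D OMe are expected to survive at 0 °C.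

Compound list
1 | 2-methylbenzene-1,3,5-triol | Cc1c(O)cc(O)cc1O | starting material
2 | 3-phenylpropanoyl chloride | O=C(Cl)CCc1ccccc1 | starting material
3 | 1-(2,4,6-trihydroxy-3-methylphenyl)-3-phenylpropan-1-one | Cc1c(O)cc(O)c(C(=O)CCc2ccccc2)c1O | intermediate
4 | 1-(2,6-dihydroxy-4-methoxy-3-methylphenyl)-3-phenylpropan-1-one | COc1cc(O)c(C(=O)CCc2ccccc2)c(O)c1C | intermediate
5 | 2,4-dihydroxy-6-methoxy-5-methyl-3-(3-phenylpropanoyl)benzaldehyde | COc1c(C)c(O)c(C(=O)CCc2ccccc2)c(O)c1C=O | intermediate
6 | 2,4-bis(benzyloxy)-6-methoxy-5-methyl-3-(3-phenylpropanoyl)benzaldehyde (ArD–CHO) | COc1c(C)c(OCc2ccccc2)c(C(=O)CCc2ccccc2)c(OCc2ccccc2)c1C=O | intermediate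
7 | 2,2-dimethyl-1,3-dioxane-4,6-dione (Meldrum's acid) | CC1(C)OC(=O)CC(=O)O1 | starting material
8 | 5-[(ArD)methylidene]-2,2-dimethyl-1,3-dioxane-4,6-dione (not isolated) | CC1(C)OC(=O)C(=Cc2c(OC)c(C)c(OCc3ccccc3)c(C(=O)CCc3ccccc3)c2OCc2ccccc2)C(=O)O1 | intermediate
9 | 5-[(ArD)methyl]-2,2-dimethyl-1,3-dioxane-4,6-dione (not isolated) | CC1(C)OC(=O)C(Cc2c(OC)c(C)c(OCc3ccccc3)c(C(=O)CCc3ccccc3)c2OCc2ccccc2)C(=O)O1 | intermediate
10 | 3-[2,4-bis(benzyloxy)-6-methoxy-5-methyl-3-(3-phenylpropanoyl)phenyl]propanoic acid | OC(=O)CCc1c(OC)c(C)c(OCc2ccccc2)c(C(=O)CCc2ccccc2)c1OCc1ccccc1 | intermediate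
11 | 5-[3-(ArD)-1-hydroxypropylidene]-2,2-dimethyl-1,3-dioxane-4,6-dione | CC1(C)OC(=O)C(=C(O)CCc2c(OC)c(C)c(OCc3ccccc3)c(C(=O)CCc3ccccc3)c2OCc2ccccc2)C(=O)O1 | intermediate
12 | 2-methoxy-1-phenylethan-1-one | COCC(=O)c1ccccc1 | starting material
13 | tert-butyl{[(Z)-2-methoxy-1-phenylethenyl]oxy}dimethylsilane | CO/C=C(\O[Si](C)(C)C(C)(C)C)c1ccccc1 | intermediate
14 | 5-(ArD)pent-1-ene-1,3-dione (acylketene, not isolated) | O=C=CC(=O)CCc1c(OC)c(C)c(OCc2ccccc2)c(C(=O)CCc2ccccc2)c1OCc1ccccc1 | intermediate
15 | 2-{[tert-butyl(dimethyl)silyl]oxy}-6-[2-(ArD)ethyl]-3-methoxy-2-phenyl-2,3-dihydro-4H-pyran-4-one (racemic diastereomer mixture, not isolated) | COC1C(=O)C=C(CCc2c(OC)c(C)c(OCc3ccccc3)c(C(=O)CCc3ccccc3)c2OCc2ccccc2)OC1(O[Si](C)(C)C(C)(C)C)c1ccccc1 | intermediate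
16 | 6-[2-(ArD)ethyl]-3-methoxy-2-phenyl-4H-pyran-4-one | COc1c(-c2ccccc2)oc(CCc2c(OC)c(C)c(OCc3ccccc3)c(C(=O)CCc3ccccc3)c2OCc2ccccc2)cc1=O | intermediate
17 | 6-[2-(ArD)ethyl]-5-iodo-3-methoxy-2-phenyl-4H-pyran-4-one | COc1c(-c2ccccc2)oc(CCc2c(OC)c(C)c(OCc3ccccc3)c(C(=O)CCc3ccccc3)c2OCc2ccccc2)c(I)c1=O | intermediate
18 | methyl prop-2-ynoate | C#CC(=O)OC | starting material
19 | methyl 3-{6-[2-(ArD)ethyl]-3-methoxy-4-oxo-2-phenyl-4H-pyran-5-yl}prop-2-ynoate | COC(=O)C#Cc1c(CCc2c(OC)c(C)c(OCc3ccccc3)c(C(=O)CCc3ccccc3)c2OCc2ccccc2)oc(-c2ccccc2)c(OC)c1=O | intermediate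
20 | methyl (2E)-3-{6-[2-(ArD)ethyl]-3-methoxy-4-oxo-2-phenyl-4H-pyran-5-yl}-3-methoxyprop-2-enoate | COC(=O)/C=C(/OC)c1c(CCc2c(OC)c(C)c(OCc3ccccc3)c(C(=O)CCc3ccccc3)c2OCc2ccccc2)oc(-c2ccccc2)c(OC)c1=O | intermediate
21 | 8-[(ArD)methyl]-3,5-dimethoxy-2-phenyl-4H-chromene-4,7(8H)-dione (racemic at C8, not isolated) | COC1=CC(=O)C(Cc2c(OC)c(C)c(OCc3ccccc3)c(C(=O)CCc3ccccc3)c2OCc2ccccc2)C2=C1C(=O)C(OC)=C(c1ccccc1)O2 | intermediate
22 | 8-[(ArD)methyl]-7-hydroxy-3,5-dimethoxy-2-phenyl-4H-chromen-4-one | COc1cc(O)c(Cc2c(OC)c(C)c(OCc3ccccc3)c(C(=O)CCc3ccccc3)c2OCc2ccccc2)c2oc(-c3ccccc3)c(OC)c(=O)c12 | intermediate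
23 | 8-{[2,4-dihydroxy-6-methoxy-5-methyl-3-(3-phenylpropanoyl)phenyl]methyl}-5,7-dihydroxy-3-methoxy-2-phenyl-4H-chromen-4-one | COc1c(C)c(O)c(C(=O)CCc2ccccc2)c(O)c1Cc1c(O)cc(O)c2c(=O)c(OC)c(-c3ccccc3)oc12 | target

Total step count: 13. Longest linear sequence: 12 steps (steps 1–6 and 8–13; step 7 is a one-step branch).

Steps most likely to fail

Step 12. The dienolate may fail to acylate the weakly electrophilic, vinylogous-carbonate-like ester. Proton shuffling to the ring D enolate, intermolecular condensation or persistence of an unreactive Z enol ether would then consume the material instead of ring closure. The fallback uses known chemistry, sets out from 4 and returns at 23, building the bridge instead of ring A. Commercial 2-methoxy-1-(2,4,6-trihydroxyphenyl)ethan-1-one is heated with benzoic anhydride and sodium benzoate (Allan–Robinson condensation, 180 °C) to give 5-hydroxy-3-methoxy-4-oxo-2-phenyl-4H-chromen-7-yl benzoate F1. Saponification (KOH, aqueous EtOH, then acid) gives 5,7-dihydroxy-3-methoxy-2-phenyl-4H-chromen-4-one F2. Mannich aminomethylation (aqueous CH2O, Me2NH, EtOH), which 5,7-dihydroxyflavones undergo at C8, gives 8-[(dimethylamino)methyl]-5,7-dihydroxy-3-methoxy-2-phenyl-4H-chromen-4-one F3. Heating F3 with phenol 4 in dioxane at 100 °C should expel dimethylamine to form the ortho-quinone methide, which the single free, doubly oxygen-activated ring carbon of 4 intercepts to give 23 directly.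

Step 8. The acylketene may be lost to dimerisation, or to proton and silyl transfer between the acidic acyl Meldrum's acid and the enol ether, before the slower cycloaddition with a trisubstituted alkene takes place. The fallback sets out from 6 and returns at 16, forming the ethylene link by lateral alkylation instead. Aldehyde 6 is reduced chemoselectively (NaBH4, MeOH/THF, −20 °C; the di-ortho-substituted ketone reacts far more slowly) to 1-[2,6-bis(benzyloxy)-3-(hydroxymethyl)-4-methoxy-5-methylphenyl]-3-phenylpropan-1-one F4. PBr3 (CH2Cl2, 0 °C) converts it into 1-[2,6-bis(benzyloxy)-3-(bromomethyl)-4-methoxy-5-methylphenyl]-3-phenylpropan-1-one F5. In parallel, commercial 2,2,6-trimethyl-4H-1,3-dioxin-4-one, a neutral acetylketene source used in excess, is heated with 13 (PhMe, 110 °C) to give 2-{[tert-butyl(dimethyl)silyl]oxy}-3-methoxy-6-methyl-2-phenyl-2,3-dihydro-4H-pyran-4-one F6. Treatment with TsOH in the same pot gives 3-methoxy-6-methyl-2-phenyl-4H-pyran-4-one F7. Lateral deprotonation of F7 (LiN(SiMe3)2, THF, −78 °C) and alkylation of the dienolate with F5, added last at −78 °C, gives 16.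

Step 10. Base-induced oligomerisation and copper-mediated homocoupling of methyl propiolate may outrun cross-coupling at the hindered C5–I bond. The fallback sets out from 17 and returns at 19, building the ester on a robust alkyne. Sonogashira coupling with ethynyltrimethylsilane (Pd(PPh3)2Cl2, CuI, iPr2NEt, THF, 50 °C) gives 6-[2-(ArD)ethyl]-3-methoxy-2-phenyl-5-[(trimethylsilyl)ethynyl]-4H-pyran-4-one F8. Desilylation (K2CO3, MeOH, 0 °C) gives 6-[2-(ArD)ethyl]-5-ethynyl-3-methoxy-2-phenyl-4H-pyran-4-one F9. Palladium-catalysed oxidative methoxycarbonylation of the terminal alkyne (PdCl2 cat., CuCl2, NaOAc, CO 1 atm, MeOH, rt) then gives 19.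

Further compounds
F1 | step 12 | 5-hydroxy-3-methoxy-4-oxo-2-phenyl-4H-chromen-7-yl benzoate | COc1c(-c2ccccc2)oc2cc(OC(=O)c3ccccc3)cc(O)c2c1=O
F2 | step 12 | 5,7-dihydroxy-3-methoxy-2-phenyl-4H-chromen-4-one | COc1c(-c2ccccc2)oc2cc(O)cc(O)c2c1=O
F3 | step 12 | 8-[(dimethylamino)methyl]-5,7-dihydroxy-3-methoxy-2-phenyl-4H-chromen-4-one | COc1c(-c2ccccc2)oc2c(CN(C)C)c(O)cc(O)c2c1=O
F4 | step 8 | 1-[2,6-bis(benzyloxy)-3-(hydroxymethyl)-4-methoxy-5-methylphenyl]-3-phenylpropan-1-one | COc1c(C)c(OCc2ccccc2)c(C(=O)CCc2ccccc2)c(OCc2ccccc2)c1CO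
F5 | step 8 | 1-[2,6-bis(benzyloxy)-3-(bromomethyl)-4-methoxy-5-methylphenyl]-3-phenylpropan-1-one | COc1c(C)c(OCc2ccccc2)c(C(=O)CCc2ccccc2)c(OCc2ccccc2)c1CBr
F6 | step 8 | 2-{[tert-butyl(dimethyl)silyl]oxy}-3-methoxy-6-methyl-2-phenyl-2,3-dihydro-4H-pyran-4-one (racemic diastereomer mixture, not isolated) | COC1C(=O)C=C(C)OC1(O[Si](C)(C)C(C)(C)C)c1ccccc1
F7 | step 8 | 3-methoxy-6-methyl-2-phenyl-4H-pyran-4-one | COc1c(-c2ccccc2)oc(C)cc1=O
F8 | step 10 | 6-[2-(ArD)ethyl]-3-methoxy-2-phenyl-5-[(trimethylsilyl)ethynyl]-4H-pyran-4-one | COc1c(-c2ccccc2)oc(CCc2c(OC)c(C)c(OCc3ccccc3)c(C(=O)CCc3ccccc3)c2OCc2ccccc2)c(C#C[Si](C)(C)C)c1=O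
F9 | step 10 | 6-[2-(ArD)ethyl]-5-ethynyl-3-methoxy-2-phenyl-4H-pyran-4-one | COc1c(-c2ccccc2)oc(CCc2c(OC)c(C)c(OCc3ccccc3)c(C(=O)CCc3ccccc3)c2OCc2ccccc2)c(C#C)c1=O
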